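**Strategy**

The acylphloroglucinol ring is built, not acylated. It is disconnected at C2–C3 and C1–C6: ring carbons C3–C6, with the oxygens on C4 and C6, come from an acetoacetate-derived 1,3-bis(silyloxy) diene, while C1 with its 11-phenylundecanoyl group and C2 with its oxygen come from a 3-ethoxy ynone. A single Diels–Alder/aromatisation step forms both ring bonds, closes the only new ring and sets the ketone and all three ring oxygens in their final 1,2,4,6 pattern, exploiting the alternating oxygenation of the ring as matched donor–acceptor polarity. The ynone is made from 11-phenylundecanoic acid and ethoxyacetylene; a final de-ethylation reveals the symmetric triol.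

Key step: step 5

Remark: the silyl enol ether and the diene are taken as E/Z mixtures and drawn without double-bond geometry, since both isomers converge on the same arene; the target has no stereocentre.

**Route**

Step 1
Reactants: 1 methyl acetoacetate
Product: 2 methyl 3-(trimethylsilyloxy)but-2-enoate (E/Z mixture)
Conditions: TMSCl, Et3N, hexane, rt; filtration, distillation
Reagents that add atoms: chlorotrimethylsilane, C[Si](C)(C)Cl
Why: Silyl enol ether formation by soft enolisation, in which the amine deprotonates the acidic β-keto ester, the enolate oxygen is trapped by the silyl chloride and insoluble triethylammonium chloride drives the reaction in hexane.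

Step 2
Reactants: 2 methyl 3-(trimethylsilyloxy)but-2-enoate
Product: 4 1-methoxy-1,3-bis(trimethylsilyloxy)buta-1,3-diene, via lithium dienolate 3 (not isolated)
Conditions: LiN(i-Pr)2 (LDA), THF, −78 °C; TMSCl, −78 °C to rt; non-aqueous work-up
Reagents that add atoms: chlorotrimethylsilane, C[Si](C)(C)Cl
Why: Kinetic γ-deprotonation of the vinylogous ester gives the extended dienolate 3, whose ester-derived oxygen is silylated (ketene silyl acetal formation), the standard two-stage route to this diene, which is kept away from water because it hydrolyses readily.

Step 3
Reactants: 5 11-phenylundecanoic acid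
Product: 7 N-methoxy-N-methyl-11-phenylundecanamide, via acyl imidazole 6 (not isolated)
Conditions: 1,1'-carbonyldiimidazole, CH2Cl2, rt; MeNH(OMe)·HCl, rt
Reagents that add atoms: N,O-dimethylhydroxylamine hydrochloride, CNOC.Cl
Why: Carboxyl activation as the acyl imidazole 6 followed by aminolysis (Weinreb amide formation), a standard amide coupling in which the released imidazole serves as base and no other group in the molecule can react.

Step 4
Reactants: 7 N-methoxy-N-methyl-11-phenylundecanamide; 8 ethoxyacetylene
Product: 11 1-ethoxy-13-phenyltridec-1-yn-3-one, via lithium ethoxyacetylide 9 (not isolated), via tetrahedral lithium adduct 10 (not isolated)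
Conditions: 8, n-BuLi, THF, −78 °C; then 7, −78 to 0 °C; inverse quench into cold sat. aq NH4Cl
Reagents that add atoms: none
Why: Weinreb ketone synthesis, in which acetylide 9 adds once to the amide to give the chelated tetrahedral adduct 10 that survives until the cold quench, so a second addition to the ynone is excluded and the near-neutral work-up spares the acid-sensitive alkoxyalkyne.

Step 5
Reactants: 4 1-methoxy-1,3-bis(trimethylsilyloxy)buta-1,3-diene; 11 1-ethoxy-13-phenyltridec-1-yn-3-one
Product: 14 1-(2-ethoxy-4,6-dihydroxyphenyl)-11-phenylundecan-1-one, via cyclohexadiene cycloadduct 12 (not isolated), via bis-silyl aryl ether 13 (not isolated)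
Conditions: 4 (2 equiv), toluene, rt to 80 °C; then 1 M HCl, THF, rt
Reagents that add atoms: none
Why: The electron-rich diene 4 and the acyl-activated alkyne of 11 should combine in a polar, asynchronous Diels–Alder reaction in which the CH2 terminus of 4 bonds first to the ethoxy-bearing alkyne carbon (the C2–C3 ring bond) and the ketene acetal carbon then bonds to the carbon next to the ketone (the C1–C6 ring bond), giving cyclohexa-1,4-diene 12. Adduct 12 holds methoxy and silyloxy on one sp3 carbon with a CH2 across the ring, so 1,4-elimination of methanol aromatises it to 13, and dilute acid then removes both silyl groups to give 14. The closest known reaction type is the Diels–Alder/aromatisation of 1,3-dioxygenated silyloxy dienes with acetylenic ketones and esters to give resorcinols, here with a less usual 3-alkoxy ynone as dienophile. The single ring is closed by intermolecular (4+2) cycloaddition, both ring bonds arising in the same operation; should the process be stepwise (Mukaiyama–Michael addition, then six-membered Claisen-type closure onto the ester-derived carbon), it leads to the same arene. No stereocentre survives, because the acetal carbon of 12 is racemic and is flattened on aromatisation, and either ketene acetal geometry of 4 serves. Only regioselectivity is required, and it is secured by matched polarisation: the largest HOMO coefficient of 4 lies on its CH2 terminus and the largest LUMO coefficient of 11 on the carbon β to the ketone, the ethoxy donor slowing the reaction but polarising the alkyne in the same sense as the ketone.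

Step 6
Reactants: 14 1-(2-ethoxy-4,6-dihydroxyphenyl)-11-phenylundecan-1-one
Product: 16 1-(2,4,6-trihydroxyphenyl)-11-phenylundecan-1-one, via aryl borate 15 (not isolated)
Conditions: BBr3 (5 equiv), CH2Cl2, −78 °C to rt; then ice-water
Reagents that add atoms: none
Why: Lewis-acid dealkylation of an aryl alkyl ether, in which boron binds the ethoxy oxygen, bromide removes the ethyl group by SN2 displacement and hydrolysis of the aryl borate 15 frees the third phenol; BBr3 is preferred to the milder BCl3 because the free C6 phenol already locks the ketone into a boron chelate, leaving no chelation assistance for the C2 ether, while the ketone, the saturated chain and the terminal phenyl ring are inert.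

**Compound list**

1 | methyl acetoacetate | CC(=O)CC(=O)OC | starting material
2 | methyl 3-(trimethylsilyloxy)but-2-enoate (E/Z mixture) | COC(=O)C=C(C)O[Si](C)(C)C | intermediate
3 | lithium 1-methoxy-3-(trimethylsilyloxy)buta-1,3-dien-1-olate (lithium dienolate, not isolated) | COC(O[Li])=CC(=C)O[Si](C)(C)C | intermediate
4 | 1-methoxy-1,3-bis(trimethylsilyloxy)buta-1,3-diene (either ketene acetal geometry) | COC(O[Si](C)(C)C)=CC(=C)O[Si](C)(C)C | intermediate
5 | 11-phenylundecanoic acid | OC(=O)CCCCCCCCCCc1ccccc1 | starting material
6 | 1-(1H-imidazol-1-yl)-11-phenylundecan-1-one (acyl imidazole, not isolated) | O=C(CCCCCCCCCCc1ccccc1)n1ccnc1 | intermediate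
7 | N-methoxy-N-methyl-11-phenylundecanamide | CON(C)C(=O)CCCCCCCCCCc1ccccc1 | intermediate
8 | ethoxyacetylene | CCOC#C | starting material
9 | lithium ethoxyacetylide (not isolated) | CCOC#C[Li] | intermediate
10 | lithium 1-ethoxy-3-[methoxy(methyl)amino]-13-phenyltridec-1-yn-3-olate (racemic tetrahedral adduct, not isolated) | CCOC#CC(O[Li])(CCCCCCCCCCc1ccccc1)N(C)OC | intermediate
11 | 1-ethoxy-13-phenyltridec-1-yn-3-one | CCOC#CC(=O)CCCCCCCCCCc1ccccc1 | intermediate
12 | 1-[2-ethoxy-6-methoxy-4,6-bis(trimethylsilyloxy)cyclohexa-1,4-dien-1-yl]-11-phenylundecan-1-one (racemic cycloadduct, not isolated) | CCOC1=C(C(=O)CCCCCCCCCCc2ccccc2)C(OC)(O[Si](C)(C)C)C=C(O[Si](C)(C)C)C1 | intermediate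
13 | 1-[2-ethoxy-4,6-bis(trimethylsilyloxy)phenyl]-11-phenylundecan-1-one (not isolated) | CCOc1cc(O[Si](C)(C)C)cc(O[Si](C)(C)C)c1C(=O)CCCCCCCCCCc1ccccc1 | intermediate
14 | 1-(2-ethoxy-4,6-dihydroxyphenyl)-11-phenylundecan-1-one | CCOc1cc(O)cc(O)c1C(=O)CCCCCCCCCCc1ccccc1 | intermediate
15 | 1-[2,4,6-tris(dibromoboryloxy)phenyl]-11-phenylundecan-1-one (boron-bound intermediate in its simplest form, not isolated) | O=C(CCCCCCCCCCc1ccccc1)c1c(OB(Br)Br)cc(OB(Br)Br)cc1OB(Br)Br | intermediate
16 | 1-(2,4,6-trihydroxyphenyl)-11-phenylundecan-1-one | O=C(CCCCCCCCCCc1ccccc1)c1c(O)cc(O)cc1O | target

**Step count and risks**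

Total step count: 6. Longest linear sequence: 4 steps (steps 3, 4, 5 and 6 from acid 5; equally steps 1, 2, 5 and 6 from keto ester 1).

Most likely to fail, in order of risk:

Step 5. The ethoxy donor lowers the dienophilic reactivity of the alkyne, so heating may be needed, and under heating the diene may decompose or transfer a silyl group instead of cycloadding. Addition of the diene terminus to the ketone carbonyl (1,2-addition) may also compete with attack at the alkyne. The fallback gives up ring construction and acylates a preformed ring. It sets out from 5, which is converted with oxalyl chloride and catalytic DMF in CH2Cl2 into 11-phenylundecanoyl chloride F1. Friedel–Crafts acylation of commercial phloroglucinol (Oc1cc(O)cc(O)c1) with F1 and AlCl3 in nitrobenzene at rt to 60 °C should give the mono-C-acyl product directly, so the fallback comes back to the route at 16.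

Step 4. The N,O-dimethylhydroxylamine released at the quench may add in conjugate fashion to the push-pull ynone, and the alkoxyalkyne may be hydrated during work-up or chromatography. The fallback avoids the liberated amine by going through the alcohol oxidation level. It sets out from 7, which is reduced with i-Bu2AlH in THF at −78 °C to 11-phenylundecanal F2. Addition of lithium ethoxyacetylide 9 in THF at −78 °C should give racemic 1-ethoxy-13-phenyltridec-1-yn-3-ol F3. Oxidation of this propargylic alcohol with activated MnO2 in CH2Cl2 under neutral conditions should give the ynone, so the fallback comes back to the route at 11.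

Step 6. Dealkylation of the hindered ether next to the boron-chelated ketone may stop short of completion, and forcing Lewis-acid conditions may cause loss of the acyl group from the electron-rich ring. The fallback changes the protecting group so that no Lewis acid is needed. It sets out from 7, which is treated with lithium tert-butoxyacetylide F4, generated from tert-butyl ethynyl ether (CC(C)(C)OC#C, a known reagent) and n-BuLi in THF at −78 °C, to give 1-tert-butoxy-13-phenyltridec-1-yn-3-one F5. Cycloaddition of F5 with 4 at or below room temperature (tert-butyl alkynyl ethers fragment on heating), followed by mild desilylation with NH4F in MeOH, should give 1-(2-tert-butoxy-4,6-dihydroxyphenyl)-11-phenylundecan-1-one F6. Acidolysis of the aryl tert-butyl ether with CF3CO2H in CH2Cl2 at 0 °C should then release the third phenol, so the fallback comes back to the route at 16.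

**Further compounds**

F1 | step 5 | 11-phenylundecanoyl chloride | O=C(Cl)CCCCCCCCCCc1ccccc1
F2 | step 4 | 11-phenylundecanal | O=CCCCCCCCCCCc1ccccc1
F3 | step 4 | racemic 1-ethoxy-13-phenyltridec-1-yn-3-ol | CCOC#CC(O)CCCCCCCCCCc1ccccc1
F4 | step 6 | lithium tert-butoxyacetylide | CC(C)(C)OC#C[Li]
F5 | step 6 | 1-tert-butoxy-13-phenyltridec-1-yn-3-one | CC(C)(C)OC#CC(=O)CCCCCCCCCCc1ccccc1
F6 | step 6 | 1-(2-tert-butoxy-4,6-dihydroxyphenyl)-11-phenylundecan-1-one | CC(C)(C)Oc1cc(O)cc(O)c1C(=O)CCCCCCCCCCc1ccccc1
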